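**Plan**

- Retrosynthetic cuts: the two disubstituted C11=C12 / C11′=C12′ double bonds next to the central C10 unit (Wittig), the C7=C8 bond of each end (HWE), and in each ring the bond from the ketone carbon to the vinylic CH together with the bond from the gem-dimethyl carbon to the chain-bearing CH (carotenoid numbering).
- Enabling feature: in each 4-substituted 3,5,5-trimethylcyclohex-2-enone ring, C(=O)–CH2–CMe2 is an enoate read as acyl carbon plus β-carbon, and CH=C(Me)–CH(C7) is a dienolate read as γ- plus α-carbon. Ring, three methyls and first chain carbon are therefore two molecules of one C5 ester.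
- Forward order: the ring is made first by a [3+3] Michael–Claisen cyclodimerization (step 1); ketalization moves the ring alkene; the chain grows C10 → C15 (HWE, reduction); then C15 + C10 + C15 by two successive Wittig reactions.
- Stereochemistry: the ring stereocentre formed in step 1 is deliberately flattened in step 2 and re-created at the C15 stage by a catalyst-controlled enantioselective β,γ→α,β olefin isomerization. The two pseudo-enantiomeric catalysts give the (S)- and (R)-C15 units, which are attached one after the other so that only the (6S,6′R) compound can form.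
- Chain geometry: E from the HWE step, the E-phosphonate, the all-E dialdehyde and thermal Z→E equilibration of the Wittig-formed bonds.

Key step: step 1

Remark: by the CIP rules the target as drawn is (6S,6′R); with its symmetric chain this is the achiral meso form, so its two end groups are mirror images. The quinine-derived catalyst is taken to give the (S)-unit; if the sense proves opposite, the two catalysts exchange roles.

**Route**

Step 1
Reactants: 1 methyl 3-methylbut-2-enoate (two molecules)
Product: 4 racemic methyl 2,6,6-trimethyl-4-oxocyclohex-2-ene-1-carboxylate, via potassium dienolate 2 (not isolated), via Michael adduct enolate 3 (not isolated)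
Conditions: t-BuOK (0.55 equiv), THF, 0 °C → 50 °C; then 1 M HCl to pH 4
Reagents that add atoms: none
Why: t-BuOK reversibly removes a γ-proton of 1; the α-carbon of dienolate 2 adds to the β,β-dimethyl terminus of a second molecule of 1 (Michael) to give 3, proton transfer from the doubly activated α-CH re-forms a dienolate, and its γ-carbon acylates the remote ester (Claisen/Dieckmann) with loss of methoxide, which deprotonates the product to a vinylogous β-keto ester enolate. The closest known reaction types are the consecutive Michael–Claisen [3+3] annulation of enolates with acrylates to cyclohexane-1,3-diones and the conjugate addition of allylic carbanions to 3-methylbut-2-enoates used in chrysanthemate synthesis. The ring closes by a 6-(enolexo)-exo-trig acyl substitution; α-attack at that stage would need a four-membered ring, so only the γ-carbon can cyclize. The one new stereocentre (the ester-bearing ring carbon) is formed without control and is planar in the product enolate; racemic 4, with any Δ1 tautomer, is acceptable because step 2 removes this centre. The step needs α- over γ-Michael and 1,4- over 1,2-addition: the first rests on the innate α-selectivity of ester dienolates, the second on the reversibility of carbonyl addition at the hindered conjugated ester, while the cyclized product is trapped as its stabilized enolate.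

Step 2
Reactants: 4 racemic methyl 2,6,6-trimethyl-4-oxocyclohex-2-ene-1-carboxylate
Product: 5 methyl 7,9,9-trimethyl-1,4-dioxaspiro[4.5]dec-7-ene-8-carboxylate
Conditions: HOCH2CH2OH (3 equiv), p-TsOH·H2O (cat.), toluene, reflux, Dean–Stark
Reagents that add atoms: ethane-1,2-diol, OCCO
Why: Acid-catalysed ketalization in which the ring double bond moves through the dienol ether into conjugation with the ester (the usual course for isophorone-type enones), so both enantiomers of 4 converge on one achiral ketal.

Step 3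
Reactants: 5 methyl 7,9,9-trimethyl-1,4-dioxaspiro[4.5]dec-7-ene-8-carboxylate
Product: 6 (7,9,9-trimethyl-1,4-dioxaspiro[4.5]dec-7-en-8-yl)methanol
Conditions: DIBAL-H (2.5 equiv), CH2Cl2, −78 → 0 °C; Rochelle salt work-up
Reagents that add atoms: none
Why: 1,2-Reduction of a conjugated ester to the allylic alcohol by DIBAL-H; the ketal is inert to hydride and to the neutral work-up.

Step 4
Reactants: 6 (7,9,9-trimethyl-1,4-dioxaspiro[4.5]dec-7-en-8-yl)methanol
Product: 7 7,9,9-trimethyl-1,4-dioxaspiro[4.5]dec-7-ene-8-carbaldehyde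
Conditions: activated MnO2 (15 equiv), CH2Cl2, rt
Reagents that add atoms: none
Why: Selective MnO2 oxidation of an allylic alcohol to the enal, as for β-cyclogeraniol to β-cyclocitral; neutral conditions leave the ketal untouched.

Step 5
Reactants: 7 7,9,9-trimethyl-1,4-dioxaspiro[4.5]dec-7-ene-8-carbaldehyde; 8 ethyl (2E)-4-(diethoxyphosphoryl)-3-methylbut-2-enoate
Product: 10 ethyl (2E,4E)-3-methyl-5-(7,9,9-trimethyl-1,4-dioxaspiro[4.5]dec-7-en-8-yl)penta-2,4-dienoate, via lithiated phosphonate 9 (not isolated)
Conditions: 8, n-BuLi, THF–DMPU, −78 °C; then 7, −78 °C → rt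
Reagents that add atoms: none
Why: Horner–Wadsworth–Emmons olefination with a vinylogous stabilized phosphonate gives the new disubstituted double bond E, the standard C10 + C5 extension of cyclocitral-type aldehydes; minor 2Z isomer is removed by chromatography.

Step 6
Reactants: 10 ethyl (2E,4E)-3-methyl-5-(7,9,9-trimethyl-1,4-dioxaspiro[4.5]dec-7-en-8-yl)penta-2,4-dienoate
Product: 11 (2E,4E)-3-methyl-5-(7,9,9-trimethyl-1,4-dioxaspiro[4.5]dec-7-en-8-yl)penta-2,4-dien-1-ol
Conditions: DIBAL-H (2.5 equiv), CH2Cl2, −78 °C; Rochelle salt work-up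
Reagents that add atoms: none
Why: DIBAL-H reduces the dienoate 1,2 to the primary allylic alcohol while the ring carbonyl is still masked as the ketal.

Step 7
Reactants: 11 (2E,4E)-3-methyl-5-(7,9,9-trimethyl-1,4-dioxaspiro[4.5]dec-7-en-8-yl)penta-2,4-dien-1-ol
Product: 12 4-[(1E,3E)-5-hydroxy-3-methylpenta-1,3-dien-1-yl]-3,5,5-trimethylcyclohex-3-en-1-one
Conditions: PPTS (0.2 equiv), THF–H2O (4:1), rt; NaHCO3 work-up
Reagents that add atoms: none
Why: Mild dioxolane hydrolysis through the oxocarbenium ion; at this acidity the tetrasubstituted, triene-conjugated double bond should stay β,γ to the ketone, as mild deketalization of Δ5-3-ketals gives the unconjugated ketones.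

Step 8
Reactants: 12 4-[(1E,3E)-5-hydroxy-3-methylpenta-1,3-dien-1-yl]-3,5,5-trimethylcyclohex-3-en-1-one
Product: 13 (4S)-4-[(1E,3E)-5-hydroxy-3-methylpenta-1,3-dien-1-yl]-3,5,5-trimethylcyclohex-2-en-1-one
Conditions: 9-amino-9-deoxy-epi-quinine (10 mol %), TFA (20 mol %), toluene, rt
Reagents that add atoms: none
Why: Enantioselective isomerization of a β,γ-unsaturated cyclohexenone by cooperative iminium–base catalysis: the primary amine forms the iminium ion, the quinuclidine removes the α-proton to give a dienamine and returns it to one face of the γ-carbon; this catalyst-controlled protonation sets the ring stereocentre, and ketone conjugation drives the shift.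

Step 9
Reactants: 12 4-[(1E,3E)-5-hydroxy-3-methylpenta-1,3-dien-1-yl]-3,5,5-trimethylcyclohex-3-en-1-one
Product: 14 (4R)-4-[(1E,3E)-5-hydroxy-3-methylpenta-1,3-dien-1-yl]-3,5,5-trimethylcyclohex-2-en-1-one
Conditions: 9-amino-9-deoxy-epi-quinidine (10 mol %), TFA (20 mol %), toluene, rt
Reagents that add atoms: none
Why: The same iminium–base olefin isomerization with the pseudo-enantiomeric catalyst should deliver the proton to the opposite face of the dienamine γ-carbon and give the mirror-image stereocentre.

Step 10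
Reactants: 13 (4S)-4-[(1E,3E)-5-hydroxy-3-methylpenta-1,3-dien-1-yl]-3,5,5-trimethylcyclohex-2-en-1-one
Product: 15 [(2E,4E)-3-methyl-5-[(1S)-2,6,6-trimethyl-4-oxocyclohex-2-en-1-yl]penta-2,4-dien-1-yl]triphenylphosphonium bromide
Conditions: PPh3·HBr (1.05 equiv), MeOH, 0 °C → rt
Reagents that add atoms: triphenylphosphine hydrobromide, [Br-].[PH+](c1ccccc1)(c1ccccc1)c1ccccc1
Why: Standard C15 Wittig-salt formation: ionization of the dienylic alcohol and capture of the pentadienyl cation by PPh3 at the terminus gives the (2E,4E) primary phosphonium salt; the ring stereocentre is not part of the reacting system.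

Step 11
Reactants: 14 (4R)-4-[(1E,3E)-5-hydroxy-3-methylpenta-1,3-dien-1-yl]-3,5,5-trimethylcyclohex-2-en-1-one
Product: 16 [(2E,4E)-3-methyl-5-[(1R)-2,6,6-trimethyl-4-oxocyclohex-2-en-1-yl]penta-2,4-dien-1-yl]triphenylphosphonium bromide
Conditions: PPh3·HBr (1.05 equiv), MeOH, 0 °C → rt
Reagents that add atoms: triphenylphosphine hydrobromide, [Br-].[PH+](c1ccccc1)(c1ccccc1)c1ccccc1
Why: Same phosphonium salt formation as step 10 in the enantiomeric series.

Step 12
Reactants: 15 [(2E,4E)-3-methyl-5-[(1S)-2,6,6-trimethyl-4-oxocyclohex-2-en-1-yl]penta-2,4-dien-1-yl]triphenylphosphonium bromide; 17 (2E,4E,6E)-2,7-dimethylocta-2,4,6-trienedial (3 equiv)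
Product: 19 (2E,4E,6E,8E,10E,12E)-2,7,11-trimethyl-13-[(1S)-2,6,6-trimethyl-4-oxocyclohex-2-en-1-yl]trideca-2,4,6,8,10,12-hexaenal, via phosphorus ylide 18 (not isolated)
Conditions: 1,2-epoxybutane, EtOH, reflux, argon, dark; excess 17 recovered
Reagents that add atoms: none
Why: Wittig olefination under base-free epoxide conditions (bromide opens the epoxide and the alkoxide forms the ylide); excess dialdehyde secures mono-olefination, the near-neutral medium protects the stereocentre γ to the enone, and the new double bond equilibrates to E on heating.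

Step 13
Reactants: 19 (2E,4E,6E,8E,10E,12E)-2,7,11-trimethyl-13-[(1S)-2,6,6-trimethyl-4-oxocyclohex-2-en-1-yl]trideca-2,4,6,8,10,12-hexaenal; 16 [(2E,4E)-3-methyl-5-[(1R)-2,6,6-trimethyl-4-oxocyclohex-2-en-1-yl]penta-2,4-dien-1-yl]triphenylphosphonium bromide
Product: 21 (6S,6′R)-ε,ε-carotene-3,3′-dione, via phosphorus ylide 20 (not isolated)
Conditions: 1,2-epoxybutane, EtOH, reflux, argon, dark; then reflux in n-heptane (Z→E), crystallization
Reagents that add atoms: none
Why: Second Wittig olefination under the same base-free conditions joins the (R)-C15 unit to the (S)-C25 aldehyde, so the two mirror-image ends are fixed by the order of addition and only the meso compound can result; thermal equilibration gives the all-E chain.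

**Compound list**

1 | methyl 3-methylbut-2-enoate | COC(=O)C=C(C)C | starting material
2 | potassium dienolate of 1 (potassium 1-methoxy-3-methylbuta-1,3-dien-1-olate) | C=C(C)C=C([O-])OC.[K+] | intermediate
3 | potassium enolate of dimethyl 3,3-dimethyl-2-(prop-1-en-2-yl)pentanedioate (Michael adduct) | COC(=O)C(C(C)=C)C(C)(C)C=C([O-])OC.[K+] | intermediate
4 | racemic methyl 2,6,6-trimethyl-4-oxocyclohex-2-ene-1-carboxylate | COC(=O)C1C(C)=CC(=O)CC1(C)C | intermediate
5 | methyl 7,9,9-trimethyl-1,4-dioxaspiro[4.5]dec-7-ene-8-carboxylate | COC(=O)C1=C(C)CC2(CC1(C)C)OCCO2 | intermediate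
6 | (7,9,9-trimethyl-1,4-dioxaspiro[4.5]dec-7-en-8-yl)methanol | OCC1=C(C)CC2(CC1(C)C)OCCO2 | intermediate
7 | 7,9,9-trimethyl-1,4-dioxaspiro[4.5]dec-7-ene-8-carbaldehyde | O=CC1=C(C)CC2(CC1(C)C)OCCO2 | intermediate
8 | ethyl (2E)-4-(diethoxyphosphoryl)-3-methylbut-2-enoate | CCOC(=O)/C=C(\C)CP(=O)(OCC)OCC | starting material
9 | lithium salt of the carbanion of 8 | CCOC(=O)/C=C(\C)[CH-]P(=O)(OCC)OCC.[Li+] | intermediate
10 | ethyl (2E,4E)-3-methyl-5-(7,9,9-trimethyl-1,4-dioxaspiro[4.5]dec-7-en-8-yl)penta-2,4-dienoate | CCOC(=O)/C=C(C)/C=C/C1=C(C)CC2(CC1(C)C)OCCO2 | intermediate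
11 | (2E,4E)-3-methyl-5-(7,9,9-trimethyl-1,4-dioxaspiro[4.5]dec-7-en-8-yl)penta-2,4-dien-1-ol | OC/C=C(C)/C=C/C1=C(C)CC2(CC1(C)C)OCCO2 | intermediate
12 | 4-[(1E,3E)-5-hydroxy-3-methylpenta-1,3-dien-1-yl]-3,5,5-trimethylcyclohex-3-en-1-one | OC/C=C(C)/C=C/C1=C(C)CC(=O)CC1(C)C | intermediate
13 | (4S)-4-[(1E,3E)-5-hydroxy-3-methylpenta-1,3-dien-1-yl]-3,5,5-trimethylcyclohex-2-en-1-one | CC1=CC(=O)CC(C)(C)[C@@H]1/C=C/C(C)=C/CO | intermediate
14 | (4R)-4-[(1E,3E)-5-hydroxy-3-methylpenta-1,3-dien-1-yl]-3,5,5-trimethylcyclohex-2-en-1-one | CC1=CC(=O)CC(C)(C)[C@H]1/C=C/C(C)=C/CO | intermediate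
15 | [(2E,4E)-3-methyl-5-[(1S)-2,6,6-trimethyl-4-oxocyclohex-2-en-1-yl]penta-2,4-dien-1-yl]triphenylphosphonium bromide | CC1=CC(=O)CC(C)(C)[C@@H]1/C=C/C(C)=C/C[P+](c1ccccc1)(c1ccccc1)c1ccccc1.[Br-] | intermediate
16 | [(2E,4E)-3-methyl-5-[(1R)-2,6,6-trimethyl-4-oxocyclohex-2-en-1-yl]penta-2,4-dien-1-yl]triphenylphosphonium bromide | CC1=CC(=O)CC(C)(C)[C@H]1/C=C/C(C)=C/C[P+](c1ccccc1)(c1ccccc1)c1ccccc1.[Br-] | intermediate
17 | (2E,4E,6E)-2,7-dimethylocta-2,4,6-trienedial | O=C/C(C)=C/C=C/C=C(C)/C=O | starting material
18 | ylide of 15, [(2E,4E)-3-methyl-5-[(1S)-2,6,6-trimethyl-4-oxocyclohex-2-en-1-yl]penta-2,4-dien-1-ylidene]triphenylphosphorane | CC1=CC(=O)CC(C)(C)[C@@H]1/C=C/C(C)=C/C=P(c1ccccc1)(c1ccccc1)c1ccccc1 | intermediate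
19 | (2E,4E,6E,8E,10E,12E)-2,7,11-trimethyl-13-[(1S)-2,6,6-trimethyl-4-oxocyclohex-2-en-1-yl]trideca-2,4,6,8,10,12-hexaenal | CC1=CC(=O)CC(C)(C)[C@@H]1/C=C/C(C)=C/C=C/C(C)=C/C=C/C=C(C)/C=O | intermediate
20 | ylide of 16, [(2E,4E)-3-methyl-5-[(1R)-2,6,6-trimethyl-4-oxocyclohex-2-en-1-yl]penta-2,4-dien-1-ylidene]triphenylphosphorane | CC1=CC(=O)CC(C)(C)[C@H]1/C=C/C(C)=C/C=P(c1ccccc1)(c1ccccc1)c1ccccc1 | intermediate
21 | (6S,6′R)-ε,ε-carotene-3,3′-dione (meso) | CC1=CC(=O)CC(C)(C)[C@@H]1/C=C/C(C)=C/C=C/C(C)=C/C=C/C=C(C)/C=C/C=C(C)/C=C/[C@H]1C(C)=CC(=O)CC1(C)C | target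

**Step count**

Total steps: 13. Longest linear sequence: 11 (steps 1–8, 10, 12, 13).

**Steps most likely to fail**

Step 1. The hindered conjugate addition may be outpaced by 1,2-acylation (Claisen self-condensation) or by attack through the γ-carbon, leading to acyclic keto esters or the regioisomeric ring. The fallback does not set out from a numbered compound: purchased 4-methylpent-3-en-2-one and methyl acetoacetate take the place of 1. They are condensed in a Robinson-type Michael–aldol–dehydration sequence (BF3·OEt2 or ZnCl2, heat), the classical access to isophorone-4-carboxylates, and the route is rejoined at 4. No new compound arises.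

Step 8 (and its mirror-image twin, step 9). Facial selectivity of the γ-protonation may be poor at a tetrasubstituted, hindered dienamine terminus, protonation may occur further along the chain, or an uncatalysed racemic shift may compete. The fallback sets out from 12: a catalytic amount of DBU in CH2Cl2 moves the double bond without stereocontrol to give the racemic enone alcohol F1. Its antipodes are then separated by preparative chromatography on a chiral stationary phase; since both are needed, neither is discarded. The route is rejoined at 13 and 14.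

Step 12 (the same concern holds for step 13). Configuration may erode by reversible deprotonation of the ring stereocentre γ to the enone by ylide or alkoxide, and over-olefination may consume the mono-aldehyde. The fallback sets out from 13 and 14 and removes the enone during the olefinations:
- Luche reduction (NaBH4, CeCl3, MeOH) gives the (4S)-diol F2 and the (4R)-diol F3, each as carbinol epimers.
- PPh3·HBr converts only the primary dienylic alcohol, giving the (1S)-hydroxy phosphonium bromide F4 and the (1R)-hydroxy phosphonium bromide F5.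
- Epoxide-mediated Wittig reaction of F4 with 17 gives the hydroxy C25 aldehyde F6; a second one with F5 gives (6S,6′R)-ε,ε-carotene-3,3′-diol F7.
- MnO2 oxidation of both ring allylic carbinols then gives 21, where the route is rejoined.

**Further compounds**

F0 | step 1 | none | none
F1 | step 8 | racemic 4-[(1E,3E)-5-hydroxy-3-methylpenta-1,3-dien-1-yl]-3,5,5-trimethylcyclohex-2-en-1-one | CC1=CC(=O)CC(C)(C)C1/C=C/C(C)=C/CO
F2 | step 12 | (4S)-4-[(1E,3E)-5-hydroxy-3-methylpenta-1,3-dien-1-yl]-3,5,5-trimethylcyclohex-2-en-1-ol (C-1 epimers) | CC1=CC(O)CC(C)(C)[C@@H]1/C=C/C(C)=C/CO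
F3 | step 12 | (4R)-4-[(1E,3E)-5-hydroxy-3-methylpenta-1,3-dien-1-yl]-3,5,5-trimethylcyclohex-2-en-1-ol (C-1 epimers) | CC1=CC(O)CC(C)(C)[C@H]1/C=C/C(C)=C/CO
F4 | step 12 | [(2E,4E)-5-[(1S)-4-hydroxy-2,6,6-trimethylcyclohex-2-en-1-yl]-3-methylpenta-2,4-dien-1-yl]triphenylphosphonium bromide (C-4 epimers) | CC1=CC(O)CC(C)(C)[C@@H]1/C=C/C(C)=C/C[P+](c1ccccc1)(c1ccccc1)c1ccccc1.[Br-]
F5 | step 12 | [(2E,4E)-5-[(1R)-4-hydroxy-2,6,6-trimethylcyclohex-2-en-1-yl]-3-methylpenta-2,4-dien-1-yl]triphenylphosphonium bromide (C-4 epimers) | CC1=CC(O)CC(C)(C)[C@H]1/C=C/C(C)=C/C[P+](c1ccccc1)(c1ccccc1)c1ccccc1.[Br-]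
F6 | step 12 | (2E,4E,6E,8E,10E,12E)-13-[(1S)-4-hydroxy-2,6,6-trimethylcyclohex-2-en-1-yl]-2,7,11-trimethyltrideca-2,4,6,8,10,12-hexaenal (C-4 epimers) | CC1=CC(O)CC(C)(C)[C@@H]1/C=C/C(C)=C/C=C/C(C)=C/C=C/C=C(C)/C=O
F7 | step 12 | (6S,6′R)-ε,ε-carotene-3,3′-diol (C-3 and C-3′ epimers) | CC1=CC(O)CC(C)(C)[C@@H]1/C=C/C(C)=C/C=C/C(C)=C/C=C/C=C(C)/C=C/C=C(C)/C=C/[C@H]1C(C)=CC(O)CC1(C)C
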